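**Plan**

- Retrosynthesis cuts C3–C4 (ten-membered ring), the O8–angeloyl bond, the lactone O–C6 bond, C6–C7, C1=C2 and C7–C8. The pieces are (S)-citramalic acid (C1, C8–C10, C14), an acrylate donor (C7, C11–C13), but-2-yn-1-ol (C4–C6, C15), a formylmethylene ylide (C2, C3) and angelic acid.
- Enabling feature: C7 carries the C11–C13 acrylate and lies between two carbinol carbons, C8 and the allylic C6, each γ to the C12 carboxyl. The carboxyl is first parked on O8 as a butenolide, then as a trans 8,12-lactone (temporary ring), and is then moved to C6 with inversion.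
- Forward order: 8,12-lactone ring (steps 5–7), opened (step 8), cis 6,12-lactone closed by O–C6 bond formation (step 9), ten-membered ring last by C3–C4 closure (step 14).
- Stereochemistry: C10 from citramalic acid; C8 from the chiral iridium catalyst; C7 (trans to C8) and C6 (anti) from the chair allylation on the butenolide ring; C6 then inverted by SN2 to the cis fusion; C3 in the ring closure.
- Alkene geometry: Z C4=C5 from anti-hydroalumination and iodination, E C1=C2 from the Wittig step, Z ester from angelic acid.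

Key step: step 9

Remark: germacranolide numbering is used (ring C1–C10, acrylate C11–C13, C14 on C10, C15 on C4). The target is read as 3S,6S,7R,8S,10S with a cis-fused 6,12-lactone, and 8, 17 and 22 are taken as purchasable.

**Route**

Step 1
Reactants: 1 but-2-yn-1-ol
Product: 3 (2Z)-3-iodobut-2-en-1-ol, via cyclic alkenylalanate 2 (not isolated)
Conditions: NaAlH2(OCH2CH2OMe)2 (Red-Al), THF, 0 °C to rt; then I2, −78 °C to 0 °C
Reagents that add atoms: iodine, II
Why: Hydroxyl-directed anti-hydroalumination of the propargylic alcohol puts aluminium on the distal carbon in a five-membered alanate, and iodinolysis with retention should give the Z iodoalkene that fixes the C4=C5 geometry (hydroalumination–iodination).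

Step 2
Reactants: 3 (2Z)-3-iodobut-2-en-1-ol
Product: 4 (2Z)-3-iodobut-2-enal
Conditions: MnO2, CH2Cl2, rt, dark
Reagents that add atoms: none
Why: MnO2 oxidation of the allylic alcohol stops at the aldehyde under neutral conditions and should leave the Z iodoalkene unchanged.

Step 3
Reactants: 5 (S)-citramalic acid
Product: 6 (2S)-2-methylbutane-1,2,4-triol
Conditions: BH3·SMe2, B(OMe)3, THF, 0 °C to rt; MeOH
Reagents that add atoms: none
Why: Borane reduces both carboxylic acids to primary alcohols and does not touch the tertiary carbinol, so the C10 stereocentre comes unchanged from the chiral pool.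

Step 4
Reactants: 6 (2S)-2-methylbutane-1,2,4-triol
Product: 7 2-[(4S)-2,2,4-trimethyl-1,3-dioxolan-4-yl]ethan-1-ol
Conditions: 2,2-dimethoxypropane, PPTS (cat.), acetone, rt
Reagents that add atoms: 2,2-dimethoxypropane, COC(C)(C)OC
Why: Acetonide formation under thermodynamic control favours the five-membered dioxolane on the 1,2-diol (O10, O1) over the six-membered dioxane and leaves the C8 alcohol free.

Step 5
Reactants: 7 2-[(4S)-2,2,4-trimethyl-1,3-dioxolan-4-yl]ethan-1-ol; 8 methyl 2-{[(tert-butoxycarbonyl)oxy]methyl}prop-2-enoate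
Product: 11 (5R)-3-methylidene-5-{[(4S)-2,2,4-trimethyl-1,3-dioxolan-4-yl]methyl}oxolan-2-one, via aldehyde 9 (not isolated), via hydroxy ester 10 (not isolated)
Conditions: [Ir(cod)Cl]2 (2.5 mol %), (R)-SEGPHOS (5 mol %; the antipode if it is the one that gives 5R), 4-cyano-3-nitrobenzoic acid (10 mol %), Cs2CO3 (20 mol %), THF, 60 °C
Reagents that add atoms: none
Why: Iridium-catalysed transfer-hydrogenative carbonyl 2-(alkoxycarbonyl)allylation: the alcohol is dehydrogenated to 9, the allyliridium species from 8 adds to it to form C7–C8 with the chiral bisphosphine setting C8 (catalyst control), and the γ-hydroxy ester 10 lactonises.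

Step 6
Reactants: 11 (5R)-3-methylidene-5-{[(4S)-2,2,4-trimethyl-1,3-dioxolan-4-yl]methyl}oxolan-2-one
Product: 13 (5S)-3-(bromomethyl)-5-{[(4S)-2,2,4-trimethyl-1,3-dioxolan-4-yl]methyl}furan-2(5H)-one, via dibromide 12 (not isolated)
Conditions: Br2, CH2Cl2, 0 °C to rt; then Et3N, 0 °C
Reagents that add atoms: bromine, BrBr
Why: Bromine addition to the exocyclic alkene followed by E2 loss of HBr from the ring CH2 should give the conjugated endocyclic butenolide carrying the allylic bromide; C8 is not involved, and the base is kept mild and cold to avoid γ-epimerisation.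

Step 7
Reactants: 13 (5S)-3-(bromomethyl)-5-{[(4S)-2,2,4-trimethyl-1,3-dioxolan-4-yl]methyl}furan-2(5H)-one; 4 (2Z)-3-iodobut-2-enal
Product: 14 (4S,5S)-4-[(1S,2Z)-1-hydroxy-3-iodobut-2-en-1-yl]-3-methylidene-5-{[(4S)-2,2,4-trimethyl-1,3-dioxolan-4-yl]methyl}oxolan-2-one
Conditions: CrCl2 (nickel-free, 4 equiv), THF, rt
Reagents that add atoms: none
Why: Nozaki–Hiyama allylation: the allylchromium from 13 attacks the aldehyde through its ring carbon C7 in a chair transition state; the ring holds C8 trans to the CH2Cr group (an E-crotyl-type reagent), so the C6 carbinol should form anti, and the C8 side chain blocks one ring face so that C6 adds trans to it, while the vinyl iodide is inert without nickel.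

Step 8
Reactants: 14 (4S,5S)-4-[(1S,2Z)-1-hydroxy-3-iodobut-2-en-1-yl]-3-methylidene-5-{[(4S)-2,2,4-trimethyl-1,3-dioxolan-4-yl]methyl}oxolan-2-one
Product: 15 (3R,4S,5Z)-4-hydroxy-3-{(1S)-1-hydroxy-2-[(4S)-2,2,4-trimethyl-1,3-dioxolan-4-yl]ethyl}-6-iodo-2-methylidenehept-5-enoic acid
Conditions: LiOH·H2O, THF/H2O (3:1), 0 °C; 1 M HCl to pH 4 at 0 °C, extraction, used at once
Reagents that add atoms: lithium hydroxide, [Li+].[OH-]
Why: Saponification of the temporary 8,12-lactone (hydroxide attack at C12) frees the carboxyl and O8 without touching a stereocentre; acetonide and vinyl iodide tolerate cold base and pH 4.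

Step 9
Reactants: 15 (3R,4S,5Z)-4-hydroxy-3-{(1S)-1-hydroxy-2-[(4S)-2,2,4-trimethyl-1,3-dioxolan-4-yl]ethyl}-6-iodo-2-methylidenehept-5-enoic acid
Product: 16 (4R,5R)-4-{(1S)-1-hydroxy-2-[(4S)-2,2,4-trimethyl-1,3-dioxolan-4-yl]ethyl}-5-[(1Z)-2-iodoprop-1-en-1-yl]-3-methylideneoxolan-2-one
Conditions: PPh3, DIAD, THF (0.01 M), −20 °C to 0 °C, acid added to the preformed betaine
Reagents that add atoms: none
Why: The PPh3/DIAD betaine is protonated by the acid and turns the allylic C6 hydroxyl into an alkoxyphosphonium ion, which the C12 carboxylate displaces from the rear with loss of Ph3PO. The closest known reaction type is the Mitsunobu lactonisation of γ-hydroxy acids with inversion. The five-membered lactone closes in the 5-exo-tet mode, the carboxylate oxygen becoming bonded to C6. C6 is the only stereocentre that changes: the carbinol set in step 7 is inverted stereospecifically, which turns the anti C6/C7 array into the cis ring fusion while C7 and C8 stay as they are. The step needs closure at C6 and not at C8, and SN2 displacement and not ionisation or acyl activation; C6 is allylic and flanked by an sp2 carbon whereas C8 is hindered by C7 and the neopentyl C9, the iodine on C4 disfavours the allyl cation and leaves the far allyl terminus fully substituted, and the cold betaine-first protocol limits lactonisation by acyl substitution. The same event leaves O8 free for the angelate.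

Step 10
Reactants: 16 (4R,5R)-4-{(1S)-1-hydroxy-2-[(4S)-2,2,4-trimethyl-1,3-dioxolan-4-yl]ethyl}-5-[(1Z)-2-iodoprop-1-en-1-yl]-3-methylideneoxolan-2-one; 17 angelic acid
Product: 19 (1S)-1-{(2R,3R)-2-[(1Z)-2-iodoprop-1-en-1-yl]-4-methylidene-5-oxooxolan-3-yl}-2-[(4S)-2,2,4-trimethyl-1,3-dioxolan-4-yl]ethyl (2Z)-2-methylbut-2-enoate, via mixed anhydride 18 (not isolated)
Conditions: 17, 2,4,6-trichlorobenzoyl chloride, Et3N, toluene, rt; then 16, toluene, 75 °C
Reagents that add atoms: none
Why: Yamaguchi esterification through the mixed anhydride without DMAP is the protocol that keeps the Z geometry of angelates, and O8 is the only free hydroxyl.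

Step 11
Reactants: 19 (1S)-1-{(2R,3R)-2-[(1Z)-2-iodoprop-1-en-1-yl]-4-methylidene-5-oxooxolan-3-yl}-2-[(4S)-2,2,4-trimethyl-1,3-dioxolan-4-yl]ethyl (2Z)-2-methylbut-2-enoate
Product: 20 (1S,3S)-3,4-dihydroxy-1-{(2R,3R)-2-[(1Z)-2-iodoprop-1-en-1-yl]-4-methylidene-5-oxooxolan-3-yl}-3-methylbutyl (2Z)-2-methylbut-2-enoate
Conditions: AcOH/THF/H2O (3:1:1), 40 °C
Reagents that add atoms: none
Why: Mild aqueous acid hydrolyses the terminal acetonide (acetal hydrolysis); lactone, angelate and vinyl iodide should be stable, and no free hydroxyl is placed to attack the lactone.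

Step 12
Reactants: 20 (1S,3S)-3,4-dihydroxy-1-{(2R,3R)-2-[(1Z)-2-iodoprop-1-en-1-yl]-4-methylidene-5-oxooxolan-3-yl}-3-methylbutyl (2Z)-2-methylbut-2-enoate
Product: 21 (1S,3S)-3-hydroxy-1-{(2R,3R)-2-[(1Z)-2-iodoprop-1-en-1-yl]-4-methylidene-5-oxooxolan-3-yl}-3-methyl-4-oxobutyl (2Z)-2-methylbut-2-enoate
Conditions: TEMPO (cat.), PhI(OAc)2, CH2Cl2, rt
Reagents that add atoms: none
Why: Oxoammonium (TEMPO) oxidation takes the primary C1 alcohol to the aldehyde; the tertiary C10 alcohol cannot be oxidised and these conditions do not cleave the glycol.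

Step 13
Reactants: 21 (1S,3S)-3-hydroxy-1-{(2R,3R)-2-[(1Z)-2-iodoprop-1-en-1-yl]-4-methylidene-5-oxooxolan-3-yl}-3-methyl-4-oxobutyl (2Z)-2-methylbut-2-enoate; 22 2-(triphenyl-λ5-phosphanylidene)acetaldehyde
Product: 23 (1S,3S,4E)-3-hydroxy-1-{(2R,3R)-2-[(1Z)-2-iodoprop-1-en-1-yl]-4-methylidene-5-oxooxolan-3-yl}-3-methyl-6-oxohex-4-en-1-yl (2Z)-2-methylbut-2-enoate
Conditions: toluene, 60 °C
Reagents that add atoms: none
Why: Wittig olefination with the stabilised formylmethylene ylide adds C2 and C3 and should give the E enal (C1=C2); the non-enolisable aldehyde reacts faster than the acrylate unit.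

Step 14
Reactants: 23 (1S,3S,4E)-3-hydroxy-1-{(2R,3R)-2-[(1Z)-2-iodoprop-1-en-1-yl]-4-methylidene-5-oxooxolan-3-yl}-3-methyl-6-oxohex-4-en-1-yl (2Z)-2-methylbut-2-enoate
Product: 24 (1E,3S,4Z,6S,7R,8S,10S)-3,10-dihydroxy-8-[(2Z)-2-methylbut-2-enoyloxy]germacra-1,4,11(13)-trien-12,6-olide (target CNP0262559.5)
Conditions: CrCl2 (10 equiv), NiCl2 (1 mol % of the chromium), DMSO/THF (3:1), 0.002 M, rt, slow addition
Reagents that add atoms: none
Why: Nozaki–Hiyama–Kishi reaction: zerovalent nickel inserts into the C4–I bond with retention of the Z geometry, transmetallation to trivalent chromium gives an alkenylchromium that adds 1,2 to the enal at high dilution to close the ten-membered ring at C3–C4; the C3 carbinol is set in the ring-closing transition state (macrocyclic substrate control, the 3S isomer needing addition to the Re face of the aldehyde), and the free tertiary alcohol, lactone and angelate are tolerated.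

**Compound list**

1 | but-2-yn-1-ol | CC#CCO | starting material
2 | sodium cyclic (Z)-alkenylalanate (2,2-bis(2-methoxyethoxy)-3-methyl-2,5-dihydro-1,2-oxaaluminol-2-uide) | [Na+].CC1=CCO[Al-]1(OCCOC)OCCOC | intermediate
3 | (2Z)-3-iodobut-2-en-1-ol | OC/C=C(/C)I | intermediate
4 | (2Z)-3-iodobut-2-enal | O=C/C=C(/C)I | intermediate
5 | (S)-citramalic acid, (2S)-2-hydroxy-2-methylbutanedioic acid | OC(=O)C[C@](C)(O)C(=O)O | starting material
6 | (2S)-2-methylbutane-1,2,4-triol | OCC[C@](C)(O)CO | intermediate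
7 | 2-[(4S)-2,2,4-trimethyl-1,3-dioxolan-4-yl]ethan-1-ol | OCC[C@@]1(C)COC(C)(C)O1 | intermediate
8 | methyl 2-{[(tert-butoxycarbonyl)oxy]methyl}prop-2-enoate | COC(=O)C(=C)COC(=O)OC(C)(C)C | starting material
9 | 2-[(4S)-2,2,4-trimethyl-1,3-dioxolan-4-yl]acetaldehyde | O=CC[C@@]1(C)COC(C)(C)O1 | intermediate
10 | methyl (4R)-4-hydroxy-2-methylidene-5-[(4S)-2,2,4-trimethyl-1,3-dioxolan-4-yl]pentanoate | COC(=O)C(=C)C[C@@H](O)C[C@@]1(C)COC(C)(C)O1 | intermediate
11 | (5R)-3-methylidene-5-{[(4S)-2,2,4-trimethyl-1,3-dioxolan-4-yl]methyl}oxolan-2-one | C=C1C[C@H](C[C@@]2(C)COC(C)(C)O2)OC1=O | intermediate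
12 | (5S)-3-bromo-3-(bromomethyl)-5-{[(4S)-2,2,4-trimethyl-1,3-dioxolan-4-yl]methyl}oxolan-2-one (both C3 epimers) | BrCC1(Br)C[C@H](C[C@@]2(C)COC(C)(C)O2)OC1=O | intermediate
13 | (5S)-3-(bromomethyl)-5-{[(4S)-2,2,4-trimethyl-1,3-dioxolan-4-yl]methyl}furan-2(5H)-one | BrCC1=C[C@H](C[C@@]2(C)COC(C)(C)O2)OC1=O | intermediate
14 | (4S,5S)-4-[(1S,2Z)-1-hydroxy-3-iodobut-2-en-1-yl]-3-methylidene-5-{[(4S)-2,2,4-trimethyl-1,3-dioxolan-4-yl]methyl}oxolan-2-one | C=C1C(=O)O[C@@H](C[C@@]2(C)COC(C)(C)O2)[C@@H]1[C@H](O)/C=C(/C)I | intermediate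
15 | (3R,4S,5Z)-4-hydroxy-3-{(1S)-1-hydroxy-2-[(4S)-2,2,4-trimethyl-1,3-dioxolan-4-yl]ethyl}-6-iodo-2-methylidenehept-5-enoic acid | C=C(C(=O)O)[C@H]([C@@H](O)C[C@@]1(C)COC(C)(C)O1)[C@H](O)/C=C(/C)I | intermediate
16 | (4R,5R)-4-{(1S)-1-hydroxy-2-[(4S)-2,2,4-trimethyl-1,3-dioxolan-4-yl]ethyl}-5-[(1Z)-2-iodoprop-1-en-1-yl]-3-methylideneoxolan-2-one | C=C1C(=O)O[C@@H](/C=C(/C)I)[C@H]1[C@@H](O)C[C@@]2(C)COC(C)(C)O2 | intermediate
17 | angelic acid, (2Z)-2-methylbut-2-enoic acid | C/C=C(/C)C(=O)O | starting material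
18 | (2Z)-2-methylbut-2-enoic 2,4,6-trichlorobenzoic anhydride | C/C=C(/C)C(=O)OC(=O)c1c(Cl)cc(Cl)cc1Cl | intermediate
19 | (1S)-1-{(2R,3R)-2-[(1Z)-2-iodoprop-1-en-1-yl]-4-methylidene-5-oxooxolan-3-yl}-2-[(4S)-2,2,4-trimethyl-1,3-dioxolan-4-yl]ethyl (2Z)-2-methylbut-2-enoate | C=C1C(=O)O[C@@H](/C=C(/C)I)[C@H]1[C@@H](OC(=O)/C(C)=C\C)C[C@@]2(C)COC(C)(C)O2 | intermediate
20 | (1S,3S)-3,4-dihydroxy-1-{(2R,3R)-2-[(1Z)-2-iodoprop-1-en-1-yl]-4-methylidene-5-oxooxolan-3-yl}-3-methylbutyl (2Z)-2-methylbut-2-enoate | C=C1C(=O)O[C@@H](/C=C(/C)I)[C@H]1[C@@H](OC(=O)/C(C)=C\C)C[C@](C)(O)CO | intermediate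
21 | (1S,3S)-3-hydroxy-1-{(2R,3R)-2-[(1Z)-2-iodoprop-1-en-1-yl]-4-methylidene-5-oxooxolan-3-yl}-3-methyl-4-oxobutyl (2Z)-2-methylbut-2-enoate | C=C1C(=O)O[C@@H](/C=C(/C)I)[C@H]1[C@@H](OC(=O)/C(C)=C\C)C[C@](C)(O)C=O | intermediate
22 | 2-(triphenyl-λ5-phosphanylidene)acetaldehyde | O=CC=P(c1ccccc1)(c1ccccc1)c1ccccc1 | starting material
23 | (1S,3S,4E)-3-hydroxy-1-{(2R,3R)-2-[(1Z)-2-iodoprop-1-en-1-yl]-4-methylidene-5-oxooxolan-3-yl}-3-methyl-6-oxohex-4-en-1-yl (2Z)-2-methylbut-2-enoate | C=C1C(=O)O[C@@H](/C=C(/C)I)[C@H]1[C@@H](OC(=O)/C(C)=C\C)C[C@](C)(O)/C=C/C=O | intermediate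
24 | (1E,3S,4Z,6S,7R,8S,10S)-3,10-dihydroxy-8-[(2Z)-2-methylbut-2-enoyloxy]germacra-1,4,11(13)-trien-12,6-olide | C=C1C(=O)O[C@H]2/C=C(/C)[C@@H](O)/C=C/[C@@](C)(O)C[C@H](OC(=O)/C(C)=C\C)[C@@H]12 | target

**Count and risks**

Total steps: 14. Longest linear sequence: 12 (steps 3 to 14); steps 1 and 2 form the side branch that joins at step 7.

Steps most likely to fail:

1. Step 9 (key step). What may go wrong: activation of the carboxyl instead of the hydroxyl, giving lactone closure with retention; closure at C8; or relactonisation of the hydroxy acid before it is activated. Fallback: it sets out from 14. The C6 hydroxyl is converted with MsCl and Et3N (CH2Cl2, −30 °C) into the allylic mesylate F1 while O8 is still held in the lactone. One equivalent of LiOH (THF/H2O, 0 °C) then opens the 8,12-lactone to the lithium carboxylate mesylate F2. On warming, the carboxylate displaces the sulfonate intramolecularly (SN2, 5-exo-tet) with inversion, and no base is left when the new lactone forms. The fallback comes back to the route at 16.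

2. Step 14. What may go wrong: poor facial selectivity at the new C3 carbinol, and oligomerisation competing with closure of the ten-membered ring. Fallback: it sets out from 23. The ring closure is run without regard to C3 and the C3-epimeric carbinols F3 are taken on together. MnO2 oxidises the doubly allylic alcohol to the cross-conjugated macrocyclic dienone F4. Corey–Bakshi–Shibata reduction (catecholborane, −78 °C, the oxazaborolidine enantiomer that gives the 3S alcohol) then sets C3 under reagent control. The fallback comes back to the route at 24.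

3. Step 7. What may go wrong: loss of the anti selectivity through an open transition state, weak face discrimination by the C8 side chain, or reduction of the β-iodoenal by the chromium salt. Fallback: it sets out from 13. Palladium-catalysed borylation (B2pin2, Pd2(dba)3 cat., toluene) gives the primary allylboronate F5, in which the ring still locks the E-crotyl-type geometry. Allylboration of 4 (toluene, Sc(OTf)3 cat., 0 °C to rt) must pass through the closed six-membered transition state and gives the borate ester F6 of the anti, trans adduct. Aqueous work-up releases the alcohol, and the fallback comes back to the route at 14.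

Further compounds
F1 | step 9 | (1S,2Z)-3-iodo-1-[(2S,3R)-4-methylidene-5-oxo-2-{[(4S)-2,2,4-trimethyl-1,3-dioxolan-4-yl]methyl}oxolan-3-yl]but-2-en-1-yl methanesulfonate | C=C1C(=O)O[C@@H](C[C@@]2(C)COC(C)(C)O2)[C@@H]1[C@H](OS(C)(=O)=O)/C=C(/C)I
F2 | step 9 | lithium (3R,4S,5Z)-3-{(1S)-1-hydroxy-2-[(4S)-2,2,4-trimethyl-1,3-dioxolan-4-yl]ethyl}-6-iodo-4-(methanesulfonyloxy)-2-methylidenehept-5-enoate | [Li+].C=C(C(=O)[O-])[C@H]([C@@H](O)C[C@@]1(C)COC(C)(C)O1)[C@H](OS(C)(=O)=O)/C=C(/C)I
F3 | step 14 | C3-epimeric mixture of the macrocyclic carbinol (24 and its 3-epimer) | C=C1C(=O)O[C@H]2/C=C(/C)C(O)/C=C/[C@@](C)(O)C[C@H](OC(=O)/C(C)=C\C)[C@@H]12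
F4 | step 14 | (1E,4Z,6S,7R,8S,10S)-10-hydroxy-8-[(2Z)-2-methylbut-2-enoyloxy]-3-oxogermacra-1,4,11(13)-trien-12,6-olide | C=C1C(=O)O[C@H]2/C=C(/C)C(=O)/C=C/[C@@](C)(O)C[C@H](OC(=O)/C(C)=C\C)[C@@H]12
F5 | step 7 | (5S)-3-[(4,4,5,5-tetramethyl-1,3,2-dioxaborolan-2-yl)methyl]-5-{[(4S)-2,2,4-trimethyl-1,3-dioxolan-4-yl]methyl}furan-2(5H)-one | CC1(C)OB(CC2=C[C@H](C[C@@]3(C)COC(C)(C)O3)OC2=O)OC1(C)C
F6 | step 7 | pinacol borate ester of 14 at O6 | C=C1C(=O)O[C@@H](C[C@@]2(C)COC(C)(C)O2)[C@@H]1[C@H](OB3OC(C)(C)C(C)(C)O3)/C=C(/C)I
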